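# Proposed synthesis of 4'-O-methylcupressuflavone (CNP0322111.0)

## Analysis of the target

The target is an 8,8''-linked biflavone in which unit 1 is acacetin (5,7-dihydroxy-4'-methoxyflavone, rings A, C and B) and unit 2 is apigenin (rings A'', C'' and B''), the two being joined by a single bond between C8 of ring A and C8'' of ring A''. There is no stereocentre; the only stereochemical element is the C8–C8'' axis, which is flanked by four ortho substituents (the C7 and C7'' oxygens and the ring oxygens on C8a and C8a'') and should rotate slowly, but the structure carries no descriptor for it. The sensitive groups are five free phenols, two of them chelated to the C4 and C4'' carbonyls, two 4-pyranone rings that do not tolerate strong bases or hard nucleophiles, and one aryl methyl ether at C4' that has to survive while five other phenolic oxygens are set free. The synthesis is hard for three reasons: the biaryl bond lies between two phloroglucinol-type rings and carries four ortho substituents, the three nearly equivalent oxygens of ring A'' must be told apart because one becomes O1'' and two stay hydroxyls, and only one of six phenolic oxygens is methylated. The strategy rests on the bond C4''–C4a'', in which C4'' is the carbonyl carbon of pyranone ring C'' and C4a'' is an arene carbon of ring A''. C4a'' lies ortho to the O1''-bearing C8a'', ortho to the C5'' oxygen and para to the C7'' oxygen, so it is an exceptionally nucleophilic position. The other carbon ortho to C8a'', namely C8'', is taken by the biaryl bond, so an acyl group tethered through O1'' has exactly one ring carbon to attack.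

## Retrosynthetic reasoning

Release of the hydroxyls (20 from 18). The target 20 is traced back to the pentaether 18, in which each oxygen that ends as a hydroxyl carries an isopropyl group and the C4' oxygen keeps its methyl group. Five oxygen–alkyl bonds are cut. A secondary alkyl aryl ether is cleaved by a boron Lewis acid under conditions that leave a primary methyl aryl ether alone, so the choice of alkyl group alone distinguishes the one oxygen that must stay capped. The boron-bound intermediate 19 is hydrolysed on work-up. The forward step has to remove five isopropyl groups, two of them next to carbonyls, without demethylation.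

Ring C'' at C4''–C4a'' (18 from 16). The bond between the carbonyl carbon C4'' and the arene carbon C4a'' is cut, which opens the pyranone of unit 2 to the 3-aryloxy-3-arylacrylic acid 16. This cut is preferred over O1''–C2'' or C2''–C3'' because it uses the most nucleophilic carbon of the molecule, needs no enolate chemistry beside the base-sensitive pyranone of unit 1, and allows a single regiochemical outcome. In the forward direction the carboxyl of 16 is activated as the mixed anhydride 17, which acylates C4a'' intramolecularly.

Enol ether bond O1''–C2'' (16 from 15, 15 from 14 and 12). Acid 16 comes from its ethyl ester 15 by saponification. Cutting the bond between O1'' and C2'' of 15 gives the phenol 14 and the arylpropiolate 12. The forward reaction is the conjugate addition of the phenoxide of 14 to the triple bond of 12. Anti addition places the ester cis to the aryloxy group, which is the geometry the ring closure needs.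

Biaryl bond C8–C8'' (14 from 13, 13 from 3 and 8). Phenol 14 is unmasked from its methoxymethyl ether 13, and the C8–C8'' bond of 13 is cut to the 8-iodoflavone 3 and the arylboronate 8. Cutting here lets unit 1 arrive complete from a commercial flavone, so ring C'' is the only ring the route has to build. The forward coupling must join two carbons that each carry two ortho oxygen substituents, which calls for a palladium catalyst carrying a bulky electron-rich biarylphosphine.

Unit 1 (3 from 2, 2 from 1). Iodide 3 is traced to the bis-isopropyl ether 2 by removal of the iodine at C8, and 2 to acacetin (1) by removal of the two isopropyl groups. In the forward direction, electrophilic iodination of the fully alkylated flavone is expected at C8, and the two isopropoxy groups that flank C6 reinforce this.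

Ring A'' fragment (8 from 6 through 7, 6 from 5, 5 from 4). The carbon–boron bond of 8 is cut to the aryllithium 7, which comes from 6 by directed ortho-lithiation. The oxygen destined to become O1'' carries a methoxymethyl group because an acetal ether directs lithiation to its own ortho position; this fixes the boron between the acetal oxygen and one isopropoxy group and at the same stroke marks one of the three ring oxygens as different. Dilute acid later removes the acetal, which the isopropyl ethers tolerate. Ether 6 comes from 3,5-diisopropoxyphenol (5), and 5 from phloroglucinol (4) by twofold O-alkylation.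

Side chain (12 from 10 and 11, 10 from 9). The aryl–alkyne bond of 12 is cut to the aryl iodide 10 and ethyl propiolate (11), a Sonogashira disconnection, and 10 comes from 4-iodophenol (9) by O-alkylation. The oxygen of ring B'' is capped as an isopropyl ether so that one reagent frees all five hydroxyls at the end.

## Alternatives that were turned down

Alternative 1: ring A of unit 1 made by a biomimetic pyranone-to-phloroglucinol Claisen cyclization.
- Disconnection and key step: ring A is cut at C4a–C8a. The precursor is 4-hydroxy-6-[(E)-4-(4-methoxyphenyl)-2-oxobut-3-en-1-yl]-3-(5,7,4'-tribenzyloxyflavon-8-yl)-2H-pyran-2-one A1, a 4-hydroxy-2-pyranone that already carries unit 2 on its C3. A chelating magnesium alkoxide would make the side-chain methylene carbon of A1 attack the lactone carbonyl and give the chalcone 2',4',6'-trihydroxy-4-methoxy-3'-(5,7,4'-tribenzyloxyflavon-8-yl)chalcone A2.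
- For it: ring A appears with its three oxygens in place and unprotected, so no phloroglucinol oxygens need to be differentiated on that ring. With benzyl groups only, the end game after A2 is a hydrogenolysis that cannot touch the methyl ether. On both points it is stronger than the chosen route.
- Against it: A2 still has to be closed to a flavone, and it has two hydroxyls ortho to the acyl group. Closure through the 2'-hydroxyl beside the bulky flavonyl group gives the 8,8'' linkage, closure through the less hindered 6'-hydroxyl gives the 6,8''-linked isomer, and nothing in A2 favours the wanted mode. A1 also needs a congested aryl–pyranone bond at C3, which is no easier than the biaryl coupling of the chosen route, and the pyranone of unit 2 must survive alkoxide base.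
- Comparison: the chosen route is shorter and its ring closure has one possible site only. It gives regiochemical certainty in exchange for a more delicate final deprotection.

Alternative 2: ring A'' built around the biaryl carbon by a Danheiser benzannulation.
- Disconnection and key step: ring A'' is cut at C8''–C8a'', C6''–C7'' and C4a''–C8a''. Heating 8-[(triisopropylsilyloxy)ethynyl]-5,7-bis(benzyloxy)-4'-methoxyflavone A3 with 3-ethoxycyclobut-2-en-1-one A4 would open A4 to a vinylketene that adds to the alkyne of A3 in a (2+2) sense. Ring opening and six-electron electrocyclization would then give 8-[4-ethoxy-2-hydroxy-6-(triisopropylsilyloxy)phenyl]-5,7-bis(benzyloxy)-4'-methoxyflavone A5.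
- For it: no cross-coupling at a carbon with four ortho neighbours is needed, because the biaryl carbon becomes part of a new ring. The three oxygens of ring A'' emerge in A5 already differentiated (free hydroxyl, ethyl ether, silyl ether) without statistical alkylation or directed metalation. On both points it is stronger than steps 3 to 5 and 8 of the chosen route.
- Against it: siloxyalkynes are normally reached from esters through ynolates with excess organolithium base, which the pyranone of unit 1 would not survive, so A3 is hard to make. The ethyl ether at C5'' of A5 could later be told from the C4' methyl ether only through chelation to the C4'' carbonyl. Ring C'' must still be built on A5, by the same acylative closure or another.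
- Comparison: the benzannulation replaces a handful of well-known steps by a longer and less established sequence and does not remove the final ring closure. The chosen route reaches the same kind of phenol (14) by known reactions.

Alternative 3: ring A of unit 1 made by a Diels–Alder reaction on a sulfinyl 4-pyranone.
- Disconnection and key step: ring A is cut at C8–C8a and C4a–C5. The dienophile is 2-(4-methoxyphenyl)-5-(4-methylphenylsulfinyl)-4H-pyran-4-one A6. The diene is 1-methoxy-1,3-bis(trimethylsilyloxy)-4-(5,7,4'-tribenzyloxyflavon-8-yl)buta-1,3-diene A7, which carries the whole of unit 2 on its nucleophilic terminus. Cycloaddition of A7 across C5=C6 of A6, followed by two eliminations that aromatize the new ring, would give the half-protected biflavone 5,7-dihydroxy-4'-methoxy-8-(5,7,4'-tribenzyloxyflavon-8-yl)flavone A8.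
- For it: the polarity of the diene fixes the aryl group at C8. The 5,7-diol of unit 1 appears directly in A8, and the three benzyl groups of A8 come off by hydrogenolysis with no risk to the methyl ether. It is convergent and, on the final deprotection, stronger than the chosen route.
- Against it: the carbon of A7 that must bond to C6 of A6 bears an aryl group with two ortho substituents, and the C5=C6 bond of a 4-pyranone is a reluctant dienophile even with the sulfinyl activator. Open-chain Mukaiyama–Michael products or no reaction are therefore likely. Making A7 requires a double enolization with strong amide base in the presence of a flavone, and the γ-aryl acetoacetate behind it needs C8 functionalization of unit 2 plus further steps.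
- Comparison: the step that leads to A8 is an intermolecular bond formation at a very hindered carbon, whereas the chosen key step is an intramolecular acylation at an unhindered, strongly activated carbon. The chosen route is also shorter.

Key step: step 12

Assumption: the C8–C8'' axis is drawn without a descriptor, so the target is taken as the racemic biflavone and no control of the axis is attempted.

## Route

Step 1
Reactants: 1 acacetin (5,7-dihydroxy-4'-methoxyflavone)
Product: 2 5,7-diisopropoxy-4'-methoxyflavone
Conditions: 2-bromopropane (excess), K2CO3, DMF, 80 °C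
Reagents that add atoms: 2-bromopropane, CC(C)Br
Why: Williamson ether synthesis; the 7-hydroxyl reacts first and the hydrogen-bonded 5-hydroxyl follows with excess halide and heat, as is usual for 5-hydroxyflavones.

Step 2
Reactants: 2 5,7-diisopropoxy-4'-methoxyflavone
Product: 3 8-iodo-5,7-diisopropoxy-4'-methoxyflavone
Conditions: NIS, TFA (cat.), MeCN, rt
Reagents that add atoms: N-iodosuccinimide, O=C1CCC(=O)N1I
Why: Electrophilic aromatic iodination; fully O-alkylated 5,7-dioxygenated flavones are attacked at C8 and not at C6, C6 is additionally shielded by two isopropoxy groups, and ring B is far less activated.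

Step 3
Reactants: 4 phloroglucinol
Product: 5 3,5-diisopropoxyphenol
Conditions: 2-bromopropane (2.2 equiv), K2CO3, DMF, 60 °C; chromatography
Reagents that add atoms: 2-bromopropane, CC(C)Br
Why: Williamson ether synthesis under stoichiometric control; the diether is separated from the mono- and triethers, as is common practice for 3,5-dialkoxyphenols.

Step 4
Reactants: 5 3,5-diisopropoxyphenol
Product: 6 1-(methoxymethoxy)-3,5-diisopropoxybenzene
Conditions: NaH, MOMCl, THF, 0 °C to rt
Reagents that add atoms: chloromethyl methyl ether, COCCl
Why: O-alkylation of the sodium phenoxide with an α-chloro ether (acetal protection of a phenol).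

Step 5
Reactants: 6 1-(methoxymethoxy)-3,5-diisopropoxybenzene
Product: 8 2-[2-(methoxymethoxy)-4,6-diisopropoxyphenyl]-4,4,5,5-tetramethyl-1,3,2-dioxaborolane, via aryllithium 7 (not isolated)
Conditions: n-BuLi, TMEDA, THF, 0 °C; then 2-isopropoxy-4,4,5,5-tetramethyl-1,3,2-dioxaborolane, −78 °C to rt; then H2O
Reagents that add atoms: 2-isopropoxy-4,4,5,5-tetramethyl-1,3,2-dioxaborolane, CC(C)OB1OC(C)(C)C(C)(C)O1
Why: Directed ortho-metalation followed by borylation; the chelating acetal ether is a much better directing group than an isopropoxy group, so lithium should enter between the acetal oxygen and one isopropoxy group and not between the two bulky isopropoxy groups.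

Step 6
Reactants: 9 4-iodophenol
Product: 10 1-iodo-4-isopropoxybenzene
Conditions: 2-bromopropane, K2CO3, DMF, 60 °C
Reagents that add atoms: 2-bromopropane, CC(C)Br
Why: Williamson ether synthesis on an unhindered phenol.

Step 7
Reactants: 10 1-iodo-4-isopropoxybenzene; 11 ethyl propiolate
Product: 12 ethyl 3-(4-isopropoxyphenyl)propiolate
Conditions: PdCl2(PPh3)2 (cat.), CuI (cat.), K2CO3, THF, 65 °C
Reagents that add atoms: none
Why: Sonogashira coupling of an aryl iodide with a terminal ynoate; the carbonate base replaces the usual amine, which would add to the propiolate.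

Step 8
Reactants: 3 8-iodo-5,7-diisopropoxy-4'-methoxyflavone; 8 2-[2-(methoxymethoxy)-4,6-diisopropoxyphenyl]-4,4,5,5-tetramethyl-1,3,2-dioxaborolane
Product: 13 8-[2-(methoxymethoxy)-4,6-diisopropoxyphenyl]-5,7-diisopropoxy-4'-methoxyflavone
Conditions: Pd(OAc)2 (cat.), SPhos, K3PO4, toluene/H2O, 100 °C
Reagents that add atoms: none
Why: Suzuki–Miyaura coupling; the bulky electron-rich biarylphosphine keeps palladium monoligated, which is what allows transmetalation and reductive elimination at a biaryl bond with four ortho substituents, and the pinacol ester slows protodeboronation of the 2,6-dialkoxyaryl boron partner.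

Step 9
Reactants: 13 8-[2-(methoxymethoxy)-4,6-diisopropoxyphenyl]-5,7-diisopropoxy-4'-methoxyflavone
Product: 14 8-(2-hydroxy-4,6-diisopropoxyphenyl)-5,7-diisopropoxy-4'-methoxyflavone
Conditions: conc. HCl (cat.), MeOH/THF, 50 °C
Reagents that add atoms: none
Why: Acid-catalysed transacetalization removes the methoxymethyl group; isopropyl and methyl aryl ethers and the flavone are stable to dilute protic acid.

Step 10
Reactants: 14 8-(2-hydroxy-4,6-diisopropoxyphenyl)-5,7-diisopropoxy-4'-methoxyflavone; 12 ethyl 3-(4-isopropoxyphenyl)propiolate
Product: 15 ethyl (Z)-3-[2-(5,7-diisopropoxy-4'-methoxyflavon-8-yl)-3,5-diisopropoxyphenoxy]-3-(4-isopropoxyphenyl)acrylate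
Conditions: Cs2CO3, DMF, 80 °C
Reagents that add atoms: none
Why: Oxa-Michael addition of a phenoxide to an arylpropiolate (first stage of the Ruhemann flavone synthesis); anti addition should place the ester cis to the aryloxy group (Z), and any E isomer is carried along because both converge in step 12.

Step 11
Reactants: 15 ethyl (Z)-3-[2-(5,7-diisopropoxy-4'-methoxyflavon-8-yl)-3,5-diisopropoxyphenoxy]-3-(4-isopropoxyphenyl)acrylate
Product: 16 (Z)-3-[2-(5,7-diisopropoxy-4'-methoxyflavon-8-yl)-3,5-diisopropoxyphenoxy]-3-(4-isopropoxyphenyl)acrylic acid
Conditions: LiOH, THF/MeOH/H2O, 40 °C; then 1 M HCl, 0 °C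
Reagents that add atoms: lithium hydroxide, [Li+].[OH-]
Why: Saponification by acyl–oxygen cleavage; the carboxylate formed is protected against conjugate attack, and the pyranone of unit 1 tolerates mild aqueous LiOH.

Step 12
Reactants: 16 (Z)-3-[2-(5,7-diisopropoxy-4'-methoxyflavon-8-yl)-3,5-diisopropoxyphenoxy]-3-(4-isopropoxyphenyl)acrylic acid
Product: 18 5,7,5'',7'',4'''-penta-O-isopropyl ether of the target (5,7-diisopropoxy-8-[5,7-diisopropoxy-2-(4-isopropoxyphenyl)-4-oxo-4H-chromen-8-yl]-4'-methoxyflavone), via mixed trifluoroacetic anhydride 17 (not isolated)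
Conditions: TFAA, CH2Cl2, 0 °C to rt
Reagents that add atoms: none
Why: Trifluoroacetic anhydride turns the carboxyl of 16 into the mixed anhydride 17, whose acyl carbon, as the anhydride or as the acylium ion it ionises to, is a stabilised but sufficient electrophile held directly beside C4a''. C4a'' attacks it in an intramolecular Friedel–Crafts acylation (electrophilic aromatic substitution), and loss of the proton from the arenium ion restores ring A'' and leaves the C4'' ketone, so that pyranone ring C'' is closed at C4''–C4a''. The closest known reaction type is the acid-promoted cyclization of 3-aryloxy-3-arylacrylic acids to flavones (second stage of the Ruhemann flavone synthesis), together with the acylation of phenol ethers by acyl trifluoroacetates. Ring C'' closes in a 6-exo-trig mode, the carbonyl oxygen staying outside the new six-membered ring. No stereocentre is formed, and the C8–C8'' axis is carried through unchanged as the racemate. The step needs site selectivity on ring A'' and chemoselectivity among three electron-rich rings: the tether through O1'' reaches only the two carbons ortho to C8a'', one of which (C8'') bears unit 1, so only C4a'' can be acylated, and that carbon is ortho to one isopropoxy group and para to the other, whereas C6 of unit 1 is out of reach and closure onto the 4-isopropoxyphenyl ring would need a five-membered ring at a carbon meta to its alkoxy group. Any E isomer present should equilibrate with the Z isomer by reversible protonation at C3'' of the push–pull enol ether in the trifluoroacetic acid that the reaction releases, so both isomers should converge on 18. The conditions contain no strong Lewis acid, so the isopropyl ethers and the methyl ether should be retained.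

Step 13
Reactants: 18 5,7,5'',7'',4'''-penta-O-isopropyl ether of the target
Product: 20 4'-O-methylcupressuflavone (target), via pentakis(dichloroboryl) ether 19 (not isolated)
Conditions: BCl3 (excess), CH2Cl2, −78 °C to rt; then H2O, 0 °C
Reagents that add atoms: none
Why: Lewis-acid ether cleavage; BCl3 coordinates each isopropyl ether oxygen and the secondary alkyl group leaves as 2-chloropropane, giving the aryloxydichloroborane 19 that is hydrolysed on work-up. The C4' methyl ether has a primary alkyl group and no neighbouring carbonyl to assist, so it should remain.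

## Compound list

1 | acacetin (5,7-dihydroxy-4'-methoxyflavone) | COc1ccc(cc1)-c1cc(=O)c2c(O)cc(O)cc2o1 | starting material
2 | 5,7-diisopropoxy-4'-methoxyflavone | COc1ccc(cc1)-c1cc(=O)c2c(OC(C)C)cc(OC(C)C)cc2o1 | intermediate
3 | 8-iodo-5,7-diisopropoxy-4'-methoxyflavone | COc1ccc(cc1)-c1cc(=O)c2c(OC(C)C)cc(OC(C)C)c(I)c2o1 | intermediate
4 | phloroglucinol | Oc1cc(O)cc(O)c1 | starting material
5 | 3,5-diisopropoxyphenol | CC(C)Oc1cc(O)cc(OC(C)C)c1 | intermediate
6 | 1-(methoxymethoxy)-3,5-diisopropoxybenzene | COCOc1cc(OC(C)C)cc(OC(C)C)c1 | intermediate
7 | [2-(methoxymethoxy)-4,6-diisopropoxyphenyl]lithium (not isolated) | [Li]c1c(OCOC)cc(OC(C)C)cc1OC(C)C | intermediate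
8 | 2-[2-(methoxymethoxy)-4,6-diisopropoxyphenyl]-4,4,5,5-tetramethyl-1,3,2-dioxaborolane | COCOc1cc(OC(C)C)cc(OC(C)C)c1B1OC(C)(C)C(C)(C)O1 | intermediate
9 | 4-iodophenol | Oc1ccc(I)cc1 | starting material
10 | 1-iodo-4-isopropoxybenzene | CC(C)Oc1ccc(I)cc1 | intermediate
11 | ethyl propiolate | C#CC(=O)OCC | starting material
12 | ethyl 3-(4-isopropoxyphenyl)propiolate | CCOC(=O)C#Cc1ccc(OC(C)C)cc1 | intermediate
13 | 8-[2-(methoxymethoxy)-4,6-diisopropoxyphenyl]-5,7-diisopropoxy-4'-methoxyflavone (racemic axis) | COc1ccc(cc1)-c1cc(=O)c2c(OC(C)C)cc(OC(C)C)c(-c3c(OCOC)cc(OC(C)C)cc3OC(C)C)c2o1 | intermediate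
14 | 8-(2-hydroxy-4,6-diisopropoxyphenyl)-5,7-diisopropoxy-4'-methoxyflavone (racemic axis) | COc1ccc(cc1)-c1cc(=O)c2c(OC(C)C)cc(OC(C)C)c(-c3c(O)cc(OC(C)C)cc3OC(C)C)c2o1 | intermediate
15 | ethyl (Z)-3-[2-(5,7-diisopropoxy-4'-methoxyflavon-8-yl)-3,5-diisopropoxyphenoxy]-3-(4-isopropoxyphenyl)acrylate | CCOC(=O)/C=C(\Oc1cc(OC(C)C)cc(OC(C)C)c1-c1c(OC(C)C)cc(OC(C)C)c2c(=O)cc(-c3ccc(OC)cc3)oc12)c1ccc(OC(C)C)cc1 | intermediate
16 | (Z)-3-[2-(5,7-diisopropoxy-4'-methoxyflavon-8-yl)-3,5-diisopropoxyphenoxy]-3-(4-isopropoxyphenyl)acrylic acid | OC(=O)/C=C(\Oc1cc(OC(C)C)cc(OC(C)C)c1-c1c(OC(C)C)cc(OC(C)C)c2c(=O)cc(-c3ccc(OC)cc3)oc12)c1ccc(OC(C)C)cc1 | intermediate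
17 | mixed anhydride of 16 with trifluoroacetic acid (not isolated) | FC(F)(F)C(=O)OC(=O)/C=C(\Oc1cc(OC(C)C)cc(OC(C)C)c1-c1c(OC(C)C)cc(OC(C)C)c2c(=O)cc(-c3ccc(OC)cc3)oc12)c1ccc(OC(C)C)cc1 | intermediate
18 | 5,7-diisopropoxy-8-[5,7-diisopropoxy-2-(4-isopropoxyphenyl)-4-oxo-4H-chromen-8-yl]-4'-methoxyflavone (5,7,5'',7'',4'''-penta-O-isopropyl ether of the target) | CC(C)Oc1ccc(cc1)-c1cc(=O)c2c(OC(C)C)cc(OC(C)C)c(-c3c(OC(C)C)cc(OC(C)C)c4c(=O)cc(-c5ccc(OC)cc5)oc34)c2o1 | intermediate
19 | 5,7,5'',7'',4'''-pentakis(dichloroboryl) ether of the target (not isolated) | ClB(Cl)Oc1ccc(cc1)-c1cc(=O)c2c(OB(Cl)Cl)cc(OB(Cl)Cl)c(-c3c(OB(Cl)Cl)cc(OB(Cl)Cl)c4c(=O)cc(-c5ccc(OC)cc5)oc34)c2o1 | intermediate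
20 | 4'-O-methylcupressuflavone (5,7-dihydroxy-8-[5,7-dihydroxy-2-(4-hydroxyphenyl)-4-oxo-4H-chromen-8-yl]-2-(4-methoxyphenyl)-4H-chromen-4-one, racemic axis) | COc1ccc(-c2cc(=O)c3c(O)cc(O)c(-c4c(O)cc(O)c5c(=O)cc(-c6ccc(O)cc6)oc45)c3o2)cc1 | target

## Step count and least certain steps

Total step count: 13. Longest linear sequence: 9 steps (steps 3, 4, 5, 8, 9, 10, 11, 12, 13, from phloroglucinol).

**Step 12 (key step).** The acylium-type species is stabilised by the β-aryloxy oxygen, so closure may be slow. The liberated acid may then protonate the push–pull enol ether and cleave the aryl–oxygen–vinyl linkage (loss of the side chain), or an isopropyl ether next to a carbonyl may be lost by acidolysis. The fallback sets out from 14 and comes back at 18, building ring C'' in the classical chalcone manner. Acetylation of 14 at the free carbon ortho to the hydroxyl (Ac2O, BF3·OEt2, CH2Cl2, Fries-type, chelate-controlled) should give 8-(3-acetyl-2-hydroxy-4,6-diisopropoxyphenyl)-5,7-diisopropoxy-4'-methoxyflavone F1. Claisen–Schmidt condensation of F1 with 4-isopropoxybenzaldehyde (KOH, EtOH, rt) should give 8-{2-hydroxy-4,6-diisopropoxy-3-[(E)-3-(4-isopropoxyphenyl)acryloyl]phenyl}-5,7-diisopropoxy-4'-methoxyflavone F2. Oxidative cyclization of F2 with catalytic I2 in DMSO at 120 °C then closes ring C'' at O1''–C2'' and gives 18.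

**Step 8.** Protodeboronation of the 2,6-dialkoxyarylboronate in the aqueous base may outrun transmetalation onto the hindered arylpalladium iodide, because both partners carry two ortho oxygen substituents. The fallback sets out from 6 and 3 and comes back at 13, replacing boron by zinc under anhydrous, base-free conditions (Negishi coupling). Lithiation of 6 to 7 as in step 5 and addition of ZnCl2 should give [2-(methoxymethoxy)-4,6-diisopropoxyphenyl]zinc chloride F3. F3 is then coupled with 3 using Pd2(dba)3 and RuPhos in THF at 65 °C to give 13.

**Step 10.** Conjugate addition may stall, because the phenoxide of 14 has a bulky ortho aryl group and the ynoate 12 is deactivated by its electron-rich aryl group; prolonged heating with base may then degrade the ynoate. The fallback sets out from 12 and 14 and comes back at 15, forming the oxygen–vinyl bond by copper-catalysed coupling instead of uncatalysed addition. Hydroiodination of 12 (NaI, AcOH, 100 °C) should give ethyl (Z)-3-iodo-3-(4-isopropoxyphenyl)acrylate F4. Ullmann-type coupling of F4 with 14 (CuI, N,N-dimethylglycine, Cs2CO3, dioxane, 90 °C) should then give 15 with retention of the alkene geometry.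

**Step 5.** Lithiation may be only partly site-selective, with some metalation between the two isopropoxy groups, which would lead to an isomeric boronate that is hard to separate. The fallback sets out from 5 and comes back at 7 (and so at 8), fixing the position with a halogen before the acetal is put on. Amine-mediated ortho-bromination of the free phenol (NBS, cat. i-Pr2NH, CH2Cl2, 0 °C) should give 2-bromo-3,5-diisopropoxyphenol F5. Protection of F5 (NaH, MOMCl, THF) gives 2-bromo-1-(methoxymethoxy)-3,5-diisopropoxybenzene F6. Bromine–lithium exchange on F6 (n-BuLi, THF, −78 °C) then gives 7 at a defined position, and the borate quench of step 5 gives 8.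

**Step 3.** Partial alkylation of a triphenol gives a statistical mixture, and C-alkylation of the phloroglucinol anion may compete, so material throughput may be low. The fallback sets out from 4 and comes back at 5. Exhaustive alkylation (excess 2-bromopropane, K2CO3, DMF, 80 °C) gives 1,3,5-triisopropoxybenzene F7, and one ether of F7 is then cleaved with one equivalent of BCl3 in CH2Cl2 at −78 to 0 °C. The aryloxydichloroborane formed first deactivates the ring towards a second cleavage, and aqueous work-up gives 5.

## Further compounds

F1 | step 12 | 8-(3-acetyl-2-hydroxy-4,6-diisopropoxyphenyl)-5,7-diisopropoxy-4'-methoxyflavone | COc1ccc(cc1)-c1cc(=O)c2c(OC(C)C)cc(OC(C)C)c(-c3c(O)c(C(C)=O)c(OC(C)C)cc3OC(C)C)c2o1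
F2 | step 12 | 8-{2-hydroxy-4,6-diisopropoxy-3-[(E)-3-(4-isopropoxyphenyl)acryloyl]phenyl}-5,7-diisopropoxy-4'-methoxyflavone | COc1ccc(cc1)-c1cc(=O)c2c(OC(C)C)cc(OC(C)C)c(-c3c(O)c(C(=O)/C=C/c4ccc(OC(C)C)cc4)c(OC(C)C)cc3OC(C)C)c2o1
F3 | step 8 | [2-(methoxymethoxy)-4,6-diisopropoxyphenyl]zinc chloride | COCOc1cc(OC(C)C)cc(OC(C)C)c1[Zn]Cl
F4 | step 10 | ethyl (Z)-3-iodo-3-(4-isopropoxyphenyl)acrylate | CCOC(=O)/C=C(\I)c1ccc(OC(C)C)cc1
F5 | step 5 | 2-bromo-3,5-diisopropoxyphenol | CC(C)Oc1cc(O)c(Br)c(OC(C)C)c1
F6 | step 5 | 2-bromo-1-(methoxymethoxy)-3,5-diisopropoxybenzene | COCOc1cc(OC(C)C)cc(OC(C)C)c1Br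
F7 | step 3 | 1,3,5-triisopropoxybenzene | CC(C)Oc1cc(OC(C)C)cc(OC(C)C)c1
A1 | alternative 1 | 4-hydroxy-6-[(E)-4-(4-methoxyphenyl)-2-oxobut-3-en-1-yl]-3-(5,7,4'-tribenzyloxyflavon-8-yl)-2H-pyran-2-one | COc1ccc(/C=C/C(=O)Cc2cc(O)c(-c3c(OCc4ccccc4)cc(OCc4ccccc4)c4c(=O)cc(-c5ccc(OCc6ccccc6)cc5)oc34)c(=O)o2)cc1
A2 | alternative 1 | 2',4',6'-trihydroxy-4-methoxy-3'-(5,7,4'-tribenzyloxyflavon-8-yl)chalcone | COc1ccc(/C=C/C(=O)c2c(O)cc(O)c(-c3c(OCc4ccccc4)cc(OCc4ccccc4)c4c(=O)cc(-c5ccc(OCc6ccccc6)cc5)oc34)c2O)cc1
A3 | alternative 2 | 8-[(triisopropylsilyloxy)ethynyl]-5,7-bis(benzyloxy)-4'-methoxyflavone | COc1ccc(cc1)-c1cc(=O)c2c(OCc3ccccc3)cc(OCc3ccccc3)c(C#CO[Si](C(C)C)(C(C)C)C(C)C)c2o1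
A4 | alternative 2 | 3-ethoxycyclobut-2-en-1-one | CCOC1=CC(=O)C1
A5 | alternative 2 | 8-[4-ethoxy-2-hydroxy-6-(triisopropylsilyloxy)phenyl]-5,7-bis(benzyloxy)-4'-methoxyflavone | COc1ccc(cc1)-c1cc(=O)c2c(OCc3ccccc3)cc(OCc3ccccc3)c(-c3c(O)cc(OCC)cc3O[Si](C(C)C)(C(C)C)C(C)C)c2o1
A6 | alternative 3 | 2-(4-methoxyphenyl)-5-(4-methylphenylsulfinyl)-4H-pyran-4-one (racemic at sulfur) | COc1ccc(cc1)-c1cc(=O)c(co1)S(=O)c1ccc(C)cc1
A7 | alternative 3 | 1-methoxy-1,3-bis(trimethylsilyloxy)-4-(5,7,4'-tribenzyloxyflavon-8-yl)buta-1,3-diene (alkene geometry not defined) | COC(O[Si](C)(C)C)=CC(O[Si](C)(C)C)=Cc1c(OCc2ccccc2)cc(OCc2ccccc2)c2c(=O)cc(-c3ccc(OCc4ccccc4)cc3)oc12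
A8 | alternative 3 | 5,7-dihydroxy-4'-methoxy-8-(5,7,4'-tribenzyloxyflavon-8-yl)flavone | COc1ccc(cc1)-c1cc(=O)c2c(O)cc(O)c(-c3c(OCc4ccccc4)cc(OCc4ccccc4)c4c(=O)cc(-c5ccc(OCc6ccccc6)cc5)oc34)c2o1
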